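Ask where free monomer stops in this flask at 6.0 min, and what average chain length dp and conversion c follow.

| setting | zeta | delta | flask |
|---|---|---|---|
| free monomer | 0.20 mM | 0.20 mM | 0.20 mM |
| protic impurity | 0.060 mM | 0.060 mM | 0.0600 mM |
| initiator | 0.80 µM | 1.8 µM | 1.2 µM |
| remark | run made earlier | run made earlier |  |
| time |  |  | 6.0 min |

- zeta (time / min: monomer in chains / %, free monomer / %): 0.833: 37, 39; 1.50: 47, 27; 2.50: 53, 20; 3.00: 52, 16; 4.00: 55, 17; 5.00: 54, 15
- delta (time / min: monomer in chains / %, free monomer / %): 0.333: 36, 42; 1.00: 55, 17; 1.50: 57, 15; 2.50: 57, 15; 4.00: 56, 15; 5.00: 55, 15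

(each reading ± 1.5 percentage points)

- average number of monomer units in a chain (chains begun, living or dead) at 6.0 min
- part of the free monomer that has reacted at 6.0 min

- the average divides the monomer in chains by the number of chains begun, living and dead together
- the earlier runs do not show the number of chains; that part of a forecast is a guess

Start with free monomer. Zeta and delta both end at a reading of 15%, although delta holds 2.25 times zeta's initiator. Divide the rate of entry into chains by the rate of return from them: at a level this ratio is one, and time drops out. Keep that reading, 0.0300 mM on this flask's charge, as the floor Mf, the free monomer left when entry balances return, the equilibrium monomer concentration.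

Check that this flask reaches Mf. Its time multiplied by initiator exceeds zeta's at 3.00 min by a factor of 3.00, and zeta there already reads 16% free monomer, so I expect c = 85.0%.

Next ask where the reacted monomer went. Delta's last readings leave 0.0600 mM outside chains and free monomer, a ratio of 1.00 to the protic impurity charged. Debit one monomer per impurity, leaving 0.110 mM in chains. Guess one chain per initiator: dp = 91.7.

The forecast gave dp = 92 (1.7 to 100) and c = 85% (83% to 87%); of impurity as side reaction or as chain transfer it said: “The data cannot separate these, so the range is wide.”

The flask gives dp = 93.9 and c = 85.3%.

    free monomer + initiator → living end + monomer in chains (k = 2800 L mol⁻¹ s⁻¹)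
    free monomer + living end → monomer in chains + living end, rate k2*[living end]*[free monomer] (k = 21000 L mol⁻¹ s⁻¹)
    monomer in chains + living end → free monomer + living end, rate k3*[living end] as long as [monomer in chains] is above zero (k = 0.620 s⁻¹)
    protic impurity + free monomer → quenched substrate (k = 380 L mol⁻¹ s⁻¹)
    2 free monomer → homo dimer (k = 0.0780 L mol⁻¹ s⁻¹)
    2 initiator → spent initiator (k = 8200 L mol⁻¹ s⁻¹)

At 6.00 min this flask holds 14.7% free monomer, and Mf is 15.0% of its charge; living end stands at 0.00118 mM from 1.2 µM of initiator, 0.983 per initiator against the guess of one. Now take the neighbour charged with 0.80 mM of free monomer, all else as in this flask. Keep Mf and the impurity debit: c = 96.2%, chains receive 0.710 mM, and dp = 592. That neighbour gives c = 96.3%, 88.6% monomer in chains and dp = 593.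

(All runs are calculated for an exercise.)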